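**Plan**

- Retrosynthesis cuts first the ester C–O bond between the feruloyl carbonyl and the C2 CH2O arm, then takes the C3=C4 alkene back to a C4 ketone, and finally cuts O1–C2 and C2–C3 of the pyran ring.
- Enabling feature: C3, C4 and ring A with its C6 acetyl and C7 hydroxyl add up to 4,6-diacetylresorcinol. One acetyl serves as C4–C3 and its ortho hydroxyl as O1; the two acetyl/hydroxyl pairs are equivalent, so the linear 6-acetyl-7-hydroxy fusion results whichever pair reacts.
- Forward: silylated hydroxyacetone and the diketone (ring A present from the start) are annulated to the chromanone, closing ring B and creating C2. C4 is then reduced and dehydrated to the 2H-chromene, the silyl ether is removed, and the alcohol is esterified with O-acetylferulic acid and deacetylated.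
- Stereochemistry: the only stereocentre, C2 (R), is set by a chiral primary amine–thiourea catalyst in the annulation and is not touched afterwards; the E-alkene is carried in from ferulic acid.

Key step: step 2

Assumption: the sense of induction of the catalyst in step 2 cannot be assigned in advance and is to be established on a first run. All 2H-chromene intermediates are to be kept from light and below 50 °C, because reversible electrocyclic ring opening would racemise C2.

**Route**

Step 1
Reactants: 1 hydroxyacetone (1-hydroxypropan-2-one)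
Product: 2 1-{[tert-butyl(diphenyl)silyl]oxy}propan-2-one
Conditions: TBDPSCl, imidazole, DMF, 0 °C to rt
Reagents that add atoms: tert-butyl(chloro)diphenylsilane (TBDPSCl), CC(C)(C)[Si](Cl)(c1ccccc1)c1ccccc1
Why: Standard imidazole-mediated silylation of a primary alcohol; the tert-butyldiphenylsilyl group is chosen because it withstands the acid of step 4 and makes the CH2O arm far bulkier than the methyl group, which step 2 relies on.

Step 2
Reactants: 3 4,6-diacetylresorcinol (1.5 equiv); 2 1-{[tert-butyl(diphenyl)silyl]oxy}propan-2-one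
Product: 5 (2R)-6-acetyl-2-{[tert-butyl(diphenyl)silyl]oxymethyl}-7-hydroxy-2-methyl-2,3-dihydro-4H-chromen-4-one, via hydroxyaryl E-enone 4 (not isolated)
Conditions: 1-(trans-2-aminocyclohexyl)-3-[3,5-bis(trifluoromethyl)phenyl]thiourea (20 mol%, enantiomer chosen for the 2R configuration of 5), PhCO2H (20 mol%), toluene, 30 °C
Reagents that add atoms: none
Why: Proposed new method: the primary amine of the catalyst condenses with an acetyl group of 3 to a ketimine stabilised by the ortho hydroxyl, its enamine tautomer adds to the thiourea-bound carbonyl of 2 (aldol step, C2–C3), and loss of water gives E-enone 4, held as its conjugated iminium ion, to which the ortho phenol adds at the β-carbon (O1–C2) before hydrolysis releases 5 and the catalyst. The closest known chemistry is the racemic pyrrolidine-mediated Kabbe chromanone synthesis together with amine–thiourea-catalysed intramolecular oxa-Michael additions of activated 2'-hydroxy enones to 2-monosubstituted chromanones; building a C2 quaternary centre enantioselectively from two ketones in this way is not established. Ring B closes by a 6-endo-trig oxa-Michael addition. C2 is set under catalyst control: the covalently bound catalyst shields one face of the iminium, while the E geometry of 4, enforced by the large CH2OSi(tBu)Ph2 arm lying trans to the aroyl group, fixes which β-substituent points toward the catalyst. The step needs mono-annulation and kinetic control: the two acetyl/hydroxyl pairs of 3 are equivalent, so either gives 5, and 3 is used in excess over 2, whereas racemisation by retro-oxa-Michael opening is disfavoured because 5 has no free hydroxyl ortho to C4 to stabilise a new ketimine with the catalyst.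

Step 3
Reactants: 5 (2R)-6-acetyl-2-{[tert-butyl(diphenyl)silyl]oxymethyl}-7-hydroxy-2-methyl-2,3-dihydro-4H-chromen-4-one
Product: 6 1-[(2R)-2-{[tert-butyl(diphenyl)silyl]oxymethyl}-4,7-dihydroxy-2-methyl-3,4-dihydro-2H-chromen-6-yl]ethanone (mixture of C4 epimers)
Conditions: NaBH4 (1.2 equiv), EtOH/THF, 0 °C; aqueous NH4Cl work-up
Reagents that add atoms: none
Why: Borohydride reduction of an aryl ketone, in which the ring ketone at C4 is reduced while the C6 acetyl group, locked in a six-membered chelate with the C7 phenol(ate) and therefore the less electrophilic carbonyl (the known behaviour of chelated o-hydroxyaryl ketones), should be spared; the new C4 centre is removed in step 4 and the low temperature disfavours base-induced retro-oxa-Michael opening at C2.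

Step 4
Reactants: 6 1-[(2R)-2-{[tert-butyl(diphenyl)silyl]oxymethyl}-4,7-dihydroxy-2-methyl-3,4-dihydro-2H-chromen-6-yl]ethanone
Product: 7 1-[(2R)-2-{[tert-butyl(diphenyl)silyl]oxymethyl}-7-hydroxy-2-methyl-2H-chromen-6-yl]ethanone
Conditions: p-TsOH·H2O (5 mol%), toluene (dilute), 45 °C, exclusion of light
Reagents that add atoms: none
Why: Acid-catalysed E1 dehydration of a benzylic alcohol whose cation is stabilised by O1 (ortho) and the C7 hydroxyl (para), so loss of a C3 proton gives the conjugated 2H-chromene under conditions mild enough for the silyl ether, while C2 carries no hydrogen and is not involved.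

Step 5
Reactants: 7 1-[(2R)-2-{[tert-butyl(diphenyl)silyl]oxymethyl}-7-hydroxy-2-methyl-2H-chromen-6-yl]ethanone
Product: 8 1-[(2R)-7-hydroxy-2-(hydroxymethyl)-2-methyl-2H-chromen-6-yl]ethanone
Conditions: Bu4NF, AcOH (1:1), THF, 0 °C to rt, exclusion of light
Reagents that add atoms: none
Why: Fluoride-mediated cleavage of the silyl ether, driven by Si–F bond formation and buffered with acetic acid so that neither the aryl ketone nor the chromene meets a strongly basic alkoxide.

Step 6
Reactants: 9 ferulic acid ((2E)-3-(4-hydroxy-3-methoxyphenyl)prop-2-enoic acid)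
Product: 10 O-acetylferulic acid ((2E)-3-[4-(acetyloxy)-3-methoxyphenyl]prop-2-enoic acid)
Conditions: Ac2O, pyridine, rt; aqueous work-up
Reagents that add atoms: acetic anhydride, CC(=O)OC(C)=O
Why: Routine acetylation of the phenol, any mixed anhydride at the carboxyl group being hydrolysed on aqueous work-up, so that the phenol cannot compete as a nucleophile in step 7.

Step 7
Reactants: 8 1-[(2R)-7-hydroxy-2-(hydroxymethyl)-2-methyl-2H-chromen-6-yl]ethanone; 10 O-acetylferulic acid
Product: 11 [(2R)-6-acetyl-7-hydroxy-2-methyl-2H-chromen-2-yl]methyl (2E)-3-[4-(acetyloxy)-3-methoxyphenyl]prop-2-enoate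
Conditions: DCC, DMAP (4-dimethylaminopyridine, 10 mol%), CH2Cl2, 0 °C to rt, exclusion of light
Reagents that add atoms: none
Why: Steglich esterification (carbodiimide activation with DMAP acyl transfer) of the primary alcohol, which is far more nucleophilic than the C7 phenol that is hydrogen-bonded to and deactivated by the ortho acetyl group; any aryl ester formed there would be cleaved in step 8.

Step 8
Reactants: 11 [(2R)-6-acetyl-7-hydroxy-2-methyl-2H-chromen-2-yl]methyl (2E)-3-[4-(acetyloxy)-3-methoxyphenyl]prop-2-enoate
Product: 12 [(2R)-6-acetyl-7-hydroxy-2-methyl-2H-chromen-2-yl]methyl (2E)-3-(4-hydroxy-3-methoxyphenyl)prop-2-enoate (CNP0375196.1)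
Conditions: pyrrolidine (2.5 equiv), CH2Cl2, 0 °C, exclusion of light; dilute aqueous acid wash
Reagents that add atoms: none
Why: Chemoselective aminolysis of the aryl acetate, an activated phenyl ester, by pyrrolidine at low temperature, under which the hindered, conjugated alkyl cinnamate and the aryl ketone should stay intact.

**Compound list**

1 | hydroxyacetone (1-hydroxypropan-2-one) | CC(=O)CO | starting material
2 | 1-{[tert-butyl(diphenyl)silyl]oxy}propan-2-one | CC(=O)CO[Si](c1ccccc1)(c1ccccc1)C(C)(C)C | intermediate
3 | 4,6-diacetylresorcinol | CC(=O)c1cc(C(C)=O)c(O)cc1O | starting material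
4 | (2E)-1-(5-acetyl-2,4-dihydroxyphenyl)-4-{[tert-butyl(diphenyl)silyl]oxy}-3-methylbut-2-en-1-one | CC(=O)c1cc(C(=O)/C=C(\C)CO[Si](c2ccccc2)(c2ccccc2)C(C)(C)C)c(O)cc1O | intermediate (not isolated)
5 | (2R)-6-acetyl-2-{[tert-butyl(diphenyl)silyl]oxymethyl}-7-hydroxy-2-methyl-2,3-dihydro-4H-chromen-4-one | CC(C)(C)[Si](c1ccccc1)(c1ccccc1)OC[C@@]1(C)CC(=O)c2cc(C(C)=O)c(O)cc2O1 | intermediate
6 | 1-[(2R)-2-{[tert-butyl(diphenyl)silyl]oxymethyl}-4,7-dihydroxy-2-methyl-3,4-dihydro-2H-chromen-6-yl]ethanone, C4 epimer mixture | CC(C)(C)[Si](c1ccccc1)(c1ccccc1)OC[C@@]1(C)CC(O)c2cc(C(C)=O)c(O)cc2O1 | intermediate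
7 | 1-[(2R)-2-{[tert-butyl(diphenyl)silyl]oxymethyl}-7-hydroxy-2-methyl-2H-chromen-6-yl]ethanone | CC(C)(C)[Si](c1ccccc1)(c1ccccc1)OC[C@@]1(C)C=Cc2cc(C(C)=O)c(O)cc2O1 | intermediate
8 | 1-[(2R)-7-hydroxy-2-(hydroxymethyl)-2-methyl-2H-chromen-6-yl]ethanone | OC[C@@]1(C)C=Cc2cc(C(C)=O)c(O)cc2O1 | intermediate
9 | ferulic acid | COc1cc(/C=C/C(=O)O)ccc1O | starting material
10 | O-acetylferulic acid, (2E)-3-[4-(acetyloxy)-3-methoxyphenyl]prop-2-enoic acid | COc1cc(/C=C/C(=O)O)ccc1OC(C)=O | intermediate
11 | [(2R)-6-acetyl-7-hydroxy-2-methyl-2H-chromen-2-yl]methyl (2E)-3-[4-(acetyloxy)-3-methoxyphenyl]prop-2-enoate | COc1cc(/C=C/C(=O)OC[C@@]2(C)C=Cc3cc(C(C)=O)c(O)cc3O2)ccc1OC(C)=O | intermediate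
12 | [(2R)-6-acetyl-7-hydroxy-2-methyl-2H-chromen-2-yl]methyl (2E)-3-(4-hydroxy-3-methoxyphenyl)prop-2-enoate | COc1cc(/C=C/C(=O)OC[C@@]2(C)C=Cc3cc(C(C)=O)c(O)cc3O2)ccc1O | target

**Step count and risks**

Total steps: 8. Longest linear sequence: 7 (steps 1, 2, 3, 4, 5, 7, 8).

Steps most likely to fail:

1. Step 2. The catalyst may not discriminate well enough between the methyl and CH2OSi faces in the oxa-Michael closure, the enantiomeric purity may erode through reversible ring opening while the amine is present, and the ketone–ketone condensation may be slow. Fallback with known chemistry, setting out from 3 and 2: the classical Kabbe annulation with pyrrolidine in toluene at rt to 50 °C would give the racemic 6-acetyl-2-{[tert-butyl(diphenyl)silyl]oxymethyl}-7-hydroxy-2-methylchroman-4-one F1. This would be resolved by preparative chromatography on an amylose tris(3,5-dimethylphenylcarbamate) stationary phase. The (R)-enantiomer is 5, where the route is rejoined; the (S)-chromanone F2 is set aside and could in principle be returned to the racemate by warming with pyrrolidine.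

2. Step 3. Hydride attack on the C6 acetyl group may compete, or the reduction may stall because the phenolate deactivates both carbonyl groups. Fallback, setting out from 5: both carbonyl groups are reduced on purpose with excess NaBH4 in MeOH at rt to the (2R)-2-(silyloxymethyl)-6-(1-hydroxyethyl)-2-methylchromane-4,7-diol F3 (diastereomer mixture). 2,2-Dimethoxypropane with pyridinium p-toluenesulfonate then ties the C7 phenol and the side-chain carbinol into a six-membered acetonide, and a trace of p-TsOH dehydrates C4 to the acetonide-protected 2H-chromene F4. Aqueous AcOH/THF removes the acetonide to give the (2R)-6-(1-hydroxyethyl)-2-(silyloxymethyl)-2-methyl-2H-chromen-7-ol F5. MnO2 in CH2Cl2 oxidises the benzylic alcohol back to the acetyl group, rejoining the route at 7.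

3. Step 7. Acylation of the neopentyl-type alcohol by the conjugated, electron-rich cinnamoyl donor may be slow, so that N-acylurea formation, acetyl transfer from the aryl acetate or acylation at the C7 phenol take over. Fallback, setting out from 8: DCC/DMAP coupling with the unhindered, unconjugated diethylphosphonoacetic acid gives [(2R)-6-acetyl-7-hydroxy-2-methyl-2H-chromen-2-yl]methyl (diethoxyphosphoryl)acetate F6. Horner–Wadsworth–Emmons olefination of this with 4-formyl-2-methoxyphenyl acetate (LiCl, iPr2NEt, MeCN, rt) builds the E-cinnamate on the ester and rejoins the route at 11.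

**Further compounds**

F1 | step 2 | racemic 6-acetyl-2-{[tert-butyl(diphenyl)silyl]oxymethyl}-7-hydroxy-2-methyl-2,3-dihydro-4H-chromen-4-one | CC(C)(C)[Si](c1ccccc1)(c1ccccc1)OCC1(C)CC(=O)c2cc(C(C)=O)c(O)cc2O1
F2 | step 2 | (2S)-6-acetyl-2-{[tert-butyl(diphenyl)silyl]oxymethyl}-7-hydroxy-2-methyl-2,3-dihydro-4H-chromen-4-one | CC(C)(C)[Si](c1ccccc1)(c1ccccc1)OC[C@]1(C)CC(=O)c2cc(C(C)=O)c(O)cc2O1
F3 | step 3 | (2R)-2-{[tert-butyl(diphenyl)silyl]oxymethyl}-6-(1-hydroxyethyl)-2-methyl-3,4-dihydro-2H-chromene-4,7-diol, diastereomer mixture | CC(C)(C)[Si](c1ccccc1)(c1ccccc1)OC[C@@]1(C)CC(O)c2cc(C(C)O)c(O)cc2O1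
F4 | step 3 | (2R)-2-{[tert-butyl(diphenyl)silyl]oxymethyl}-2-methyl-2H-chromene with a 2,2,4-trimethyl-4H-1,3-dioxine (acetonide) ring fused across C6–C7 | CC(C)(C)[Si](c1ccccc1)(c1ccccc1)OC[C@@]1(C)C=Cc2cc3C(C)OC(C)(C)Oc3cc2O1
F5 | step 3 | (2R)-2-{[tert-butyl(diphenyl)silyl]oxymethyl}-6-(1-hydroxyethyl)-2-methyl-2H-chromen-7-ol | CC(C)(C)[Si](c1ccccc1)(c1ccccc1)OC[C@@]1(C)C=Cc2cc(C(C)O)c(O)cc2O1
F6 | step 7 | [(2R)-6-acetyl-7-hydroxy-2-methyl-2H-chromen-2-yl]methyl (diethoxyphosphoryl)acetate | CCOP(=O)(OCC)CC(=O)OC[C@@]1(C)C=Cc2cc(C(C)=O)c(O)cc2O1
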